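**Retrosynthetic overview**

1. The strategy rests on flavone ring B: a para-disubstituted benzene whose C4' carries the ether oxygen bonded to flavanone C6 (flanked by C5–OH and C7–OMe) and whose C1' carries flavone C2.
2. Late stage: BCl3 unmasking ⇐ flavanone C2–aryl bond by enantioselective conjugate addition of an arylboronic acid to a 6-aryloxy-5,7-dimethoxychromone ⇐ chromone from an o-hydroxyacetophenone (acetate, Fries rearrangement).
3. Flavone pyranone ring ⇐ Claisen condensation of a methyl 4-aryloxybenzoate with 2-hydroxy-4,6-bis(benzyloxy)acetophenone, then cyclodehydration.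
4. Methyl 4-aryloxybenzoate ⇐ methyl coumalate + aryl ethynyl ether by [4+2] cycloaddition and loss of CO2, so the crowded oxygen is vinylated, never arylated; ynol ether ⇐ 2,6-dimethoxybenzoquinone and trichloroethylene.
5. Ring order: flavone ring B (cycloaddition) → flavone ring C → pyranone ring of the flavanone half (as chromone) → C2 stereocentre → deprotection.

Key step: step 5

Assumption: the Pd(OCOCF3)2/t-BuPyOx catalyst is taken to show on chromones the same facial preference as on 3-substituted cyclohexenones, so the (R)-ligand is expected to give the (2S)-flavanone; the ligand antipode is the remedy if the sense proves opposite.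

**Route**

Step 1
Reactants: 1 2,6-dimethoxy-1,4-benzoquinone
Product: 2 2,6-dimethoxybenzene-1,4-diol
Conditions: Na2S2O4, EtOAc/H2O, rt, argon
Reagents that add atoms: none
Why: Na2S2O4 reduction of a 1,4-benzoquinone to its hydroquinone is a fast two-electron reduction that touches no other group.

Step 2
Reactants: 2 2,6-dimethoxybenzene-1,4-diol
Product: 3 2,6-dimethoxy-4-(methoxymethoxy)phenol
Conditions: MOMCl (1.05 equiv), i-Pr2NEt, CH2Cl2 (degassed), 0 °C → rt, argon
Reagents that add atoms: chloromethyl methyl ether, COCCl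
Why: Williamson-type O-alkylation (MOM ether formation) should go to the C4 hydroxyl, which is unhindered and the more acidic one, whereas the C1 hydroxyl is flanked and hydrogen-bonded by two methoxy groups.

Step 3
Reactants: 3 2,6-dimethoxy-4-(methoxymethoxy)phenol; 4 trichloroethylene
Product: 5 2-{[(E)-1,2-dichloroethenyl]oxy}-1,3-dimethoxy-5-(methoxymethoxy)benzene
Conditions: K2CO3, DMF, 70 °C
Reagents that add atoms: none
Why: Base-mediated O-vinylation of a phenol with trichloroethylene (anti addition of the phenoxide to dichloroacetylene generated in solution) should give the (E)-dichlorovinyl ether and needs only a small linear electrophile at the crowded oxygen.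

Step 4
Reactants: 5 2-{[(E)-1,2-dichloroethenyl]oxy}-1,3-dimethoxy-5-(methoxymethoxy)benzene
Product: 8 2-(ethynyloxy)-1,3-dimethoxy-5-(methoxymethoxy)benzene, via chloroethynyl ether 6 (not isolated), via lithium aryloxyacetylide 7 (not isolated)
Conditions: n-BuLi (2.3 equiv), Et2O, −78 → −40 °C; then H2O, −78 °C; cold neutral work-up, used at once
Reagents that add atoms: none
Why: Dehydrochlorination followed by lithium–chlorine exchange (the standard ynol ether synthesis from 1,2-dichlorovinyl ethers) should give the acetylide, which is protonated on quench, and both steps are expected to outpace ortho-lithiation of the MOM/methoxy arene at −78 °C.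

Step 5
Reactants: 8 2-(ethynyloxy)-1,3-dimethoxy-5-(methoxymethoxy)benzene; 9 methyl coumalate (methyl 2-oxo-2H-pyran-5-carboxylate)
Product: 11 methyl 4-[2,6-dimethoxy-4-(methoxymethoxy)phenoxy]benzoate, via bicyclic lactone cycloadduct 10 (not isolated)
Conditions: PhMe, 2,6-di-tert-butyl-4-methylphenol (cat.), 110 °C, sealed tube, 9 in slight excess
Reagents that add atoms: none
Why: Proposed new method: the oxygen lone pair should raise the HOMO of the ynol ether and place its largest coefficient on the terminal CH carbon, which is expected to bond first to C6 of methyl coumalate (the vinylogous acceptor position of the ester and a terminus of the electron-poor diene), the oxygen-bearing alkyne carbon then closing onto C3 in an asynchronous inverse-electron-demand [4+2] cycloaddition, after which the bridged lactone 10 should lose CO2 by retro-[4+2] and reach the benzene oxidation level without any oxidant. The closest known reaction type is the cycloaddition–decarboxylation of methyl coumalate with enol ethers, ketene acetals, ynamines and simple alkynes to para-substituted benzoates, and an aryl ethynyl ether has not been shown as the 2π partner, hence the label. Flavone ring B is closed by intermolecular cycloaddition that forms the C2'–C3' and C4'–C5' bonds in one operation, four ring carbons coming from the pyrone and two from the alkyne. No stereocentre survives, the two bridgehead centres of 10 being destroyed on aromatisation. The selectivity needed is regiochemical, ether oxygen para and not meta to the ester, and it is secured by the polarisation match between the nucleophilic alkyne terminus and pyrone C6. The two methoxy groups that make this oxygen hard to arylate are expected to help here, since they shield the ynol ether from self-condensation while the reacting alkyne carbons stay unhindered.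

Step 6
Reactants: 12 2',4',6'-trihydroxyacetophenone
Product: 13 1-[2,4-bis(benzyloxy)-6-hydroxyphenyl]ethan-1-one
Conditions: BnBr (2.1 equiv), K2CO3, DMF, rt
Reagents that add atoms: benzyl bromide, BrCc1ccccc1
Why: Williamson benzylation should stop at the dibenzyl ether because the remaining hydroxyl is hydrogen-bonded to the acetyl carbonyl and is the least nucleophilic.

Step 7
Reactants: 11 methyl 4-[2,6-dimethoxy-4-(methoxymethoxy)phenoxy]benzoate; 13 1-[2,4-bis(benzyloxy)-6-hydroxyphenyl]ethan-1-one
Product: 14 1-[2,4-bis(benzyloxy)-6-hydroxyphenyl]-3-{4-[2,6-dimethoxy-4-(methoxymethoxy)phenoxy]phenyl}propane-1,3-dione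
Conditions: NaH (4 equiv), THF, 65 °C; then aq. HCl, 0 °C
Reagents that add atoms: none
Why: Crossed Claisen condensation of the phenoxide–enolate dianion of 13 with the non-enolisable benzoate 11 should be driven to completion by irreversible deprotonation of the 1,3-diketone.

Step 8
Reactants: 14 1-[2,4-bis(benzyloxy)-6-hydroxyphenyl]-3-{4-[2,6-dimethoxy-4-(methoxymethoxy)phenoxy]phenyl}propane-1,3-dione
Product: 16 5,7-bis(benzyloxy)-2-[4-(4-hydroxy-2,6-dimethoxyphenoxy)phenyl]-4H-chromen-4-one, via flavone MOM ether 15 (not isolated)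
Conditions: HCl (1.25 M in MeOH), THF, 55 °C
Reagents that add atoms: none
Why: Acid-catalysed cyclodehydration of the o-hydroxyaryl 1,3-diketone closes the flavone pyranone ring, and the same dilute acid should transfer the MOM acetal to methanol while benzyl and methyl ethers stay.

Step 9
Reactants: 16 5,7-bis(benzyloxy)-2-[4-(4-hydroxy-2,6-dimethoxyphenoxy)phenyl]-4H-chromen-4-one
Product: 17 4-{4-[5,7-bis(benzyloxy)-4-oxo-4H-chromen-2-yl]phenoxy}-3,5-dimethoxyphenyl acetate
Conditions: Ac2O, pyridine, rt
Reagents that add atoms: acetic anhydride, CC(=O)OC(C)=O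
Why: O-acetylation of the only free phenol is routine, and isolating the ester lets the next step run without excess anhydride.

Step 10
Reactants: 17 4-{4-[5,7-bis(benzyloxy)-4-oxo-4H-chromen-2-yl]phenoxy}-3,5-dimethoxyphenyl acetate
Product: 18 2-[4-(3-acetyl-4-hydroxy-2,6-dimethoxyphenoxy)phenyl]-5,7-bis(benzyloxy)-4H-chromen-4-one
Conditions: BF3·OEt2 (3 equiv), ClCH2CH2Cl, rt → 50 °C; then aq. NaHCO3
Reagents that add atoms: none
Why: Fries rearrangement should deliver the acetyl group to one of the two equivalent carbons ortho to the ester oxygen (each also ortho and para to a methoxy group, a phloroglucinol-type position), and the high reactivity of that ring allows a moderate temperature and no anhydride, which is meant to spare the benzyl ethers.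

Step 11
Reactants: 18 2-[4-(3-acetyl-4-hydroxy-2,6-dimethoxyphenoxy)phenyl]-5,7-bis(benzyloxy)-4H-chromen-4-one
Product: 20 5,7-bis(benzyloxy)-2-{4-[(5,7-dimethoxy-4-oxo-4H-chromen-6-yl)oxy]phenyl}-4H-chromen-4-one, via enaminone 19 (not isolated)
Conditions: Me2NCH(OMe)2, PhMe, 95 °C; then TsOH·H2O (1.2 equiv), CH2Cl2, rt
Reagents that add atoms: N,N-dimethylformamide dimethyl acetal, COC(OC)N(C)C
Why: Condensation of the methyl ketone with the formamide acetal gives an enaminone, and acid then promotes 6-endo addition of the phenol and loss of dimethylamine (the enaminone chromone synthesis).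

Step 12
Reactants: 20 5,7-bis(benzyloxy)-2-{4-[(5,7-dimethoxy-4-oxo-4H-chromen-6-yl)oxy]phenyl}-4H-chromen-4-one; 21 4-(benzyloxy)phenylboronic acid
Product: 22 (2S)-2-[4-(benzyloxy)phenyl]-6-{4-[5,7-bis(benzyloxy)-4-oxo-4H-chromen-2-yl]phenoxy}-5,7-dimethoxy-2,3-dihydro-4H-chromen-4-one
Conditions: Pd(OCOCF3)2 (10 mol%), (R)-4-tert-butyl-2-(pyridin-2-yl)-4,5-dihydrooxazole [(R)-t-BuPyOx, 12 mol%], NH4PF6 (30 mol%), H2O (5 equiv), ClCH2CH2Cl, 60 °C
Reagents that add atoms: none
Why: Asymmetric conjugate addition of an arylboronic acid to a chromone under cationic divalent palladium (transmetalation, enantio-determining insertion of the C2=C3 bond, protonolysis of the palladium enolate) should set C2 as (S) through the tert-butyl group of the (R)-ligand blocking one enone face, while the 2-aryl-substituted flavone is too hindered to react.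

Step 13
Reactants: 22 (2S)-2-[4-(benzyloxy)phenyl]-6-{4-[5,7-bis(benzyloxy)-4-oxo-4H-chromen-2-yl]phenoxy}-5,7-dimethoxy-2,3-dihydro-4H-chromen-4-one
Product: 23 (2S)-6-[4-(5,7-dihydroxy-4-oxo-4H-chromen-2-yl)phenoxy]-5-hydroxy-2-(4-hydroxyphenyl)-7-methoxy-2,3-dihydro-4H-chromen-4-one
Conditions: BCl3 (1 M in CH2Cl2, excess), pentamethylbenzene, CH2Cl2, −78 → 0 °C; then MeOH/H2O
Reagents that add atoms: none
Why: BCl3 ether cleavage should remove the three benzyl groups (cation trapped by pentamethylbenzene) and the C5 methyl ether through boron chelation between O5 and the C4 carbonyl, while the non-chelated C7 methoxy group and the diaryl ether stay and the low temperature guards C2 against epimerisation by ring opening.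

**Compound list**

1 | 2,6-dimethoxy-1,4-benzoquinone | COC1=CC(=O)C=C(OC)C1=O | starting material
2 | 2,6-dimethoxybenzene-1,4-diol | COc1cc(O)cc(OC)c1O | intermediate
3 | 2,6-dimethoxy-4-(methoxymethoxy)phenol | COCOc1cc(OC)c(O)c(OC)c1 | intermediate
4 | trichloroethylene | ClC=C(Cl)Cl | starting material
5 | 2-{[(E)-1,2-dichloroethenyl]oxy}-1,3-dimethoxy-5-(methoxymethoxy)benzene | Cl/C=C(/Cl)Oc1c(OC)cc(OCOC)cc1OC | intermediate
6 | 2-[(chloroethynyl)oxy]-1,3-dimethoxy-5-(methoxymethoxy)benzene (formed in the flask) | ClC#COc1c(OC)cc(OCOC)cc1OC | intermediate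
7 | lithium 2-[2,6-dimethoxy-4-(methoxymethoxy)phenoxy]ethyn-1-ide (formed in the flask) | [Li]C#COc1c(OC)cc(OCOC)cc1OC | intermediate
8 | 2-(ethynyloxy)-1,3-dimethoxy-5-(methoxymethoxy)benzene | C#COc1c(OC)cc(OCOC)cc1OC | intermediate
9 | methyl coumalate (methyl 2-oxo-2H-pyran-5-carboxylate) | COC(=O)C1=COC(=O)C=C1 | starting material
10 | methyl 5-[2,6-dimethoxy-4-(methoxymethoxy)phenoxy]-3-oxo-2-oxabicyclo[2.2.2]octa-5,7-diene-7-carboxylate (racemic, formed in the flask) | COC(=O)C1=CC2C(=O)OC1C=C2Oc1c(OC)cc(OCOC)cc1OC | intermediate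
11 | methyl 4-[2,6-dimethoxy-4-(methoxymethoxy)phenoxy]benzoate | COC(=O)c1ccc(Oc2c(OC)cc(OCOC)cc2OC)cc1 | intermediate
12 | 2',4',6'-trihydroxyacetophenone | CC(=O)c1c(O)cc(O)cc1O | starting material
13 | 1-[2,4-bis(benzyloxy)-6-hydroxyphenyl]ethan-1-one | CC(=O)c1c(O)cc(OCc2ccccc2)cc1OCc1ccccc1 | intermediate
14 | 1-[2,4-bis(benzyloxy)-6-hydroxyphenyl]-3-{4-[2,6-dimethoxy-4-(methoxymethoxy)phenoxy]phenyl}propane-1,3-dione | O=C(CC(=O)c1ccc(Oc2c(OC)cc(OCOC)cc2OC)cc1)c1c(O)cc(OCc2ccccc2)cc1OCc1ccccc1 | intermediate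
15 | 5,7-bis(benzyloxy)-2-{4-[2,6-dimethoxy-4-(methoxymethoxy)phenoxy]phenyl}-4H-chromen-4-one (formed in the flask) | O=c1cc(-c2ccc(Oc3c(OC)cc(OCOC)cc3OC)cc2)oc2cc(OCc3ccccc3)cc(OCc3ccccc3)c12 | intermediate
16 | 5,7-bis(benzyloxy)-2-[4-(4-hydroxy-2,6-dimethoxyphenoxy)phenyl]-4H-chromen-4-one | O=c1cc(-c2ccc(Oc3c(OC)cc(O)cc3OC)cc2)oc2cc(OCc3ccccc3)cc(OCc3ccccc3)c12 | intermediate
17 | 4-{4-[5,7-bis(benzyloxy)-4-oxo-4H-chromen-2-yl]phenoxy}-3,5-dimethoxyphenyl acetate | CC(=O)Oc1cc(OC)c(Oc2ccc(-c3cc(=O)c4c(OCc5ccccc5)cc(OCc5ccccc5)cc4o3)cc2)c(OC)c1 | intermediate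
18 | 2-[4-(3-acetyl-4-hydroxy-2,6-dimethoxyphenoxy)phenyl]-5,7-bis(benzyloxy)-4H-chromen-4-one | CC(=O)c1c(O)cc(OC)c(Oc2ccc(-c3cc(=O)c4c(OCc5ccccc5)cc(OCc5ccccc5)cc4o3)cc2)c1OC | intermediate
19 | 5,7-bis(benzyloxy)-2-[4-(3-[(2E)-3-(dimethylamino)prop-2-enoyl]-4-hydroxy-2,6-dimethoxyphenoxy)phenyl]-4H-chromen-4-one (formed in the flask) | CN(C)/C=C/C(=O)c1c(O)cc(OC)c(Oc2ccc(-c3cc(=O)c4c(OCc5ccccc5)cc(OCc5ccccc5)cc4o3)cc2)c1OC | intermediate
20 | 5,7-bis(benzyloxy)-2-{4-[(5,7-dimethoxy-4-oxo-4H-chromen-6-yl)oxy]phenyl}-4H-chromen-4-one | COc1cc2occc(=O)c2c(OC)c1Oc1ccc(-c2cc(=O)c3c(OCc4ccccc4)cc(OCc4ccccc4)cc3o2)cc1 | intermediate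
21 | 4-(benzyloxy)phenylboronic acid | OB(O)c1ccc(OCc2ccccc2)cc1 | starting material
22 | (2S)-2-[4-(benzyloxy)phenyl]-6-{4-[5,7-bis(benzyloxy)-4-oxo-4H-chromen-2-yl]phenoxy}-5,7-dimethoxy-2,3-dihydro-4H-chromen-4-one | COc1cc2c(c(OC)c1Oc1ccc(-c3cc(=O)c4c(OCc5ccccc5)cc(OCc5ccccc5)cc4o3)cc1)C(=O)C[C@@H](c1ccc(OCc3ccccc3)cc1)O2 | intermediate
23 | (2S)-6-[4-(5,7-dihydroxy-4-oxo-4H-chromen-2-yl)phenoxy]-5-hydroxy-2-(4-hydroxyphenyl)-7-methoxy-2,3-dihydro-4H-chromen-4-one (CNP0269971.1) | COc1cc2c(c(O)c1Oc1ccc(-c3cc(=O)c4c(O)cc(O)cc4o3)cc1)C(=O)C[C@@H](c1ccc(O)cc1)O2 | target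

**Step count and risk**

Total step count: 13. Longest linear sequence: 12 (steps 1–5 and 7–13; step 6 is a one-step side branch).

Steps most likely to fail:

Step 5 (proposed new method). An aryloxy group is a weaker donor than an alkoxy or amino group, so the cycloaddition may be slow. Thermal oligomerisation or hydration of the ynol ether may then outrun it, and the temperature needed may erode the regiochemical preference. Fallback with known chemistry: set out from phenol 3 and join it to methyl 4-iodobenzoate by Ullmann-type O-arylation (CuI, picolinic acid, K3PO4, DMSO, 90 °C), a ligand system suited to doubly ortho-substituted phenols. This should give ester 11 directly, where the route is rejoined; no new compound is made (F0).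

Step 10. The Lewis acid may strip benzyl ethers, first the one on O5 peri to the flavone carbonyl, and the acyl group may transfer between molecules instead of migrating. Fallback: set out from phenol 16 (step 9 is skipped). Bromination with N-bromosuccinimide (1 equiv, MeCN, −20 °C) at the activated position ortho to the hydroxyl should give 5,7-bis(benzyloxy)-2-[4-(3-bromo-4-hydroxy-2,6-dimethoxyphenoxy)phenyl]-4H-chromen-4-one F1. Stille coupling with tributyl(1-ethoxyvinyl)stannane (PdCl2(PPh3)2, PhMe, 100 °C) should give 5,7-bis(benzyloxy)-2-{4-[3-(1-ethoxyethenyl)-4-hydroxy-2,6-dimethoxyphenoxy]phenyl}-4H-chromen-4-one F2. Hydrolysis of the enol ether with dilute aqueous HCl in THF at rt returns to the route at acetophenone 18.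

Step 12. Carbopalladation of the electron-rich 5,7-dioxygenated chromone may be slow, protodeboronation of the electron-rich boronic acid may use up the nucleophile, and facial discrimination may be insufficient. Fallback: set out from acetophenone 18 (step 11 is skipped). Claisen–Schmidt condensation with 4-(benzyloxy)benzaldehyde (KOH, EtOH/THF, rt) should give (2E)-3-[4-(benzyloxy)phenyl]-1-(3-{4-[5,7-bis(benzyloxy)-4-oxo-4H-chromen-2-yl]phenoxy}-6-hydroxy-2,4-dimethoxyphenyl)prop-2-en-1-one F3. Oxa-Michael ring closure (NaOAc, EtOH, reflux) should give racemic 2-[4-(benzyloxy)phenyl]-6-{4-[5,7-bis(benzyloxy)-4-oxo-4H-chromen-2-yl]phenoxy}-5,7-dimethoxy-2,3-dihydro-4H-chromen-4-one F4. Preparative HPLC on a chiral stationary phase returns to the route at 22. The separated (2R)-2-[4-(benzyloxy)phenyl]-6-{4-[5,7-bis(benzyloxy)-4-oxo-4H-chromen-2-yl]phenoxy}-5,7-dimethoxy-2,3-dihydro-4H-chromen-4-one F5 is re-equilibrated with base through the chalcone and recycled.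

Further compounds
F0 | step 5 | none | none
F1 | step 10 | 5,7-bis(benzyloxy)-2-[4-(3-bromo-4-hydroxy-2,6-dimethoxyphenoxy)phenyl]-4H-chromen-4-one | O=c1cc(-c2ccc(Oc3c(OC)cc(O)c(Br)c3OC)cc2)oc2cc(OCc3ccccc3)cc(OCc3ccccc3)c12
F2 | step 10 | 5,7-bis(benzyloxy)-2-{4-[3-(1-ethoxyethenyl)-4-hydroxy-2,6-dimethoxyphenoxy]phenyl}-4H-chromen-4-one | O=c1cc(-c2ccc(Oc3c(OC)cc(O)c(C(=C)OCC)c3OC)cc2)oc2cc(OCc3ccccc3)cc(OCc3ccccc3)c12
F3 | step 12 | (2E)-3-[4-(benzyloxy)phenyl]-1-(3-{4-[5,7-bis(benzyloxy)-4-oxo-4H-chromen-2-yl]phenoxy}-6-hydroxy-2,4-dimethoxyphenyl)prop-2-en-1-one | O=C(/C=C/c1ccc(OCc2ccccc2)cc1)c1c(O)cc(OC)c(Oc2ccc(-c3cc(=O)c4c(OCc5ccccc5)cc(OCc5ccccc5)cc4o3)cc2)c1OC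
F4 | step 12 | racemic 2-[4-(benzyloxy)phenyl]-6-{4-[5,7-bis(benzyloxy)-4-oxo-4H-chromen-2-yl]phenoxy}-5,7-dimethoxy-2,3-dihydro-4H-chromen-4-one | COc1cc2c(c(OC)c1Oc1ccc(-c3cc(=O)c4c(OCc5ccccc5)cc(OCc5ccccc5)cc4o3)cc1)C(=O)CC(c1ccc(OCc3ccccc3)cc1)O2
F5 | step 12 | (2R)-2-[4-(benzyloxy)phenyl]-6-{4-[5,7-bis(benzyloxy)-4-oxo-4H-chromen-2-yl]phenoxy}-5,7-dimethoxy-2,3-dihydro-4H-chromen-4-one | COc1cc2c(c(OC)c1Oc1ccc(-c3cc(=O)c4c(OCc5ccccc5)cc(OCc5ccccc5)cc4o3)cc1)C(=O)C[C@H](c1ccc(OCc3ccccc3)cc1)O2
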